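The bicyclo[3.2.1]oct-3-ene-2,8-dione is read as a 1,4-benzoquinone ring (C1–C5 and C8) bridged by a former E-stilbene double bond (C6–C7). The route exploits that C7 is benzylic and para to an aryl oxygen (a latent p-alkoxybenzyl cation) while C1 lies between the C2 and C8 carbonyls (a latent enol-ether carbon). In one operation a chiral titanium TADDOLate joins stilbene C6 to quinone C5 and the cation so formed is captured by C1, closing the cyclopentanone ring C1–C7–C6–C5–C8 and setting all four stereocentres. The precursors are achiral: a 2-methoxy-6-styryl-1,4-benzoquinone and tetra-O-benzylpiceatannol. The extra C3 hydroxyl then leaves via its enol triflate.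

Key step: step 5

Remark: the route is written for whichever enantiomer of the TADDOL complex [trans-2,2-dimethyl-α,α,α′,α′-tetraphenyl-1,3-dioxolane-4,5-dimethanol] gives the (5S,6S) series in step 5; a test run shows which of the two equally available ligand enantiomers is needed.

Step 1
Reactants: 1 3,4-bis(benzyloxy)benzyl chloride
Product: 2 diethyl [3,4-bis(benzyloxy)benzyl]phosphonate
Conditions: P(OEt)3 (neat, 3 equiv), 140 °C
Reagents that add atoms: triethyl phosphite, CCOP(OCC)OCC
Why: Michaelis–Arbuzov reaction, in which the benzylic chloride alkylates phosphorus and chloride then dealkylates the phosphonium salt; no stereocentre is formed.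

Step 2
Reactants: 2 diethyl [3,4-bis(benzyloxy)benzyl]phosphonate; 3 2-hydroxy-3-methoxybenzaldehyde (o-vanillin)
Product: 4 2-{(E)-2-[3,4-bis(benzyloxy)phenyl]ethenyl}-6-methoxyphenol
Conditions: KOtBu (2.3 equiv), DMF, 0 °C → rt; 1 M HCl
Reagents that add atoms: none
Why: Horner–Wadsworth–Emmons olefination with a benzylic phosphonate should give the E-alkene, the extra equivalent of base covering the free phenol as in olefinations of unprotected hydroxybenzaldehydes.

Step 3
Reactants: 4 2-{(E)-2-[3,4-bis(benzyloxy)phenyl]ethenyl}-6-methoxyphenol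
Product: 5 2-{(E)-2-[3,4-bis(benzyloxy)phenyl]ethenyl}-6-methoxycyclohexa-2,5-diene-1,4-dione
Conditions: (KSO3)2NO (2.5 equiv), KH2PO4, H2O–CH2Cl2, Bu4NHSO4, rt
Reagents that add atoms: potassium nitrosodisulfonate, [K+].[K+].[O-]S(=O)(=O)N([O])S(=O)(=O)[O-]
Why: Teuber oxidation, in which the nitrosodisulfonate radical forms the phenoxyl radical and a second equivalent adds at the free para carbon (both ortho positions are blocked) to give the p-quinone, while the alkene and benzyl ethers should be inert to this mild radical.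

Step 4
Reactants: 2 diethyl [3,4-bis(benzyloxy)benzyl]phosphonate; 6 3,5-bis(benzyloxy)benzaldehyde
Product: 7 1,2-bis(benzyloxy)-4-{(E)-2-[3,5-bis(benzyloxy)phenyl]ethenyl}benzene (tetra-O-benzylpiceatannol)
Conditions: KOtBu (1.2 equiv), THF, 0 °C → rt
Reagents that add atoms: none
Why: Horner–Wadsworth–Emmons olefination of an aromatic aldehyde with a benzylic phosphonate anion should be E-selective.

Step 5
Reactants: 5 2-{(E)-2-[3,4-bis(benzyloxy)phenyl]ethenyl}-6-methoxycyclohexa-2,5-diene-1,4-dione; 7 tetra-O-benzylpiceatannol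
Product: 10 (1S,5S,6S,7S)-7-[3,4-bis(benzyloxy)phenyl]-6-[3,5-bis(benzyloxy)phenyl]-4-{(E)-2-[3,4-bis(benzyloxy)phenyl]ethenyl}-3-hydroxybicyclo[3.2.1]oct-3-ene-2,8-dione, via benzylic cation 8 (not isolated), via O-methyloxocarbenium enolate 9 (not isolated)
Conditions: Cl2Ti(TADDOLate) (3 equiv, from TiCl4, Ti(OiPr)4 and the TADDOL enantiomer that delivers 10, 4 Å MS), CH2Cl2, −78 °C; aq. NaHCO3 at −78 °C
Reagents that add atoms: none
Why: The chiral dichlorotitanium TADDOLate chelates the C1 carbonyl and C2 methoxy oxygens of 5, the stilbene adds to quinone C5 through the carbon that carries the 3,5-bis(benzyloxy)phenyl ring because this polarity alone leaves a p-benzyloxybenzyl cation (8), and the enol-ether carbon C3 of the former quinone then captures that cation, forming the C1–C7 bond of the bicycle before chloride removes the methyl group of oxocarbenium 9. The closest known reaction type is the Lewis-acid-promoted formal [5+2] cycloaddition of 2-alkoxy-1,4-benzoquinones with (E)-1-arylalkenes, also in its titanium TADDOLate form. The cyclopentanone ring closes in a 5-(enolexo)-exo-trig cation–enol-ether cyclisation, and the seven-membered ring of the bicycle closes with it. C5 and C6 are set in the first bond formation, their absolute sense by the TADDOLate that shields one quinone face and their relative sense by the stacked approach of the 3,4-bis(benzyloxy)phenyl ring over the quinone; C7 follows from the E-alkene (trans to the C6 aryl group, endo) because ring closure should outrun C6–C7 rotation, and C1 is fixed by the bridge. The step needs attack at C5 and not at C3, secured by the chelate and by the methoxy donor on C2, and capture of the cation by C3 and not by C6 or the C4 oxygen, secured by the styryl group that blocks C6 and by the quench at −78 °C, which should keep the kinetic carbocycle from rearranging to a dihydrobenzofuran.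

Step 6
Reactants: 10 (1S,5S,6S,7S)-hexa-O-benzyl 3-hydroxy bicyclic dione
Product: 11 (1S,5S,6S,7S)-7-[3,4-bis(benzyloxy)phenyl]-6-[3,5-bis(benzyloxy)phenyl]-4-{(E)-2-[3,4-bis(benzyloxy)phenyl]ethenyl}-2,8-dioxobicyclo[3.2.1]oct-3-en-3-yl trifluoromethanesulfonate
Conditions: Tf2O (1.2 equiv), 2,6-lutidine, CH2Cl2, −78 °C
Reagents that add atoms: trifluoromethanesulfonic anhydride, O=S(=O)(OS(=O)(=O)C(F)(F)F)C(F)(F)F
Why: The C3 hydroxyl is an acidic diosphenol enol and the only free OH, so O-sulfonylation should give the enol triflate, and no stereocentre can epimerise because C1 and C5 are bridgeheads that cannot enolise.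

Step 7
Reactants: 11 (1S,5S,6S,7S)-hexa-O-benzyl enol triflate
Product: 12 (1R,5S,6S,7S)-7-[3,4-bis(benzyloxy)phenyl]-6-[3,5-bis(benzyloxy)phenyl]-4-{(E)-2-[3,4-bis(benzyloxy)phenyl]ethenyl}bicyclo[3.2.1]oct-3-ene-2,8-dione
Conditions: Pd(OAc)2 (10 mol %), PPh3 (20 mol %), HCO2H, Et3N, DMF, 50 °C
Reagents that add atoms: none
Why: Palladium-catalysed formate reduction of an enol triflate (oxidative addition of zerovalent palladium into the C3–O bond, formate exchange, loss of CO2, reductive elimination of C3–H) should give the enone and leave aryl benzyl ethers, the styryl alkene and the non-enolisable diketone untouched; the C1 descriptor changes only through the CIP priorities.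

Step 8
Reactants: 12 (1R,5S,6S,7S)-hexa-O-benzyl bicyclic enedione
Product: 13 (1R,5S,6S,7S)-7-(3,4-dihydroxyphenyl)-6-(3,5-dihydroxyphenyl)-4-[(E)-2-(3,4-dihydroxyphenyl)ethenyl]bicyclo[3.2.1]oct-3-ene-2,8-dione
Conditions: BCl3 (12 equiv), C6HMe5 (18 equiv), CH2Cl2, −78 °C; MeOH, −78 °C → rt
Reagents that add atoms: none
Why: Lewis-acid debenzylation with a non-basic cation scavenger, in which BCl3 ionises each aryl benzyl ether at low temperature and pentamethylbenzene traps the benzyl cations, should leave both alkenes, the enone and the bridgehead stereocentres unchanged.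

Compound list
1 | 3,4-bis(benzyloxy)benzyl chloride | ClCc1ccc(OCc2ccccc2)c(OCc2ccccc2)c1 | starting material
2 | diethyl [3,4-bis(benzyloxy)benzyl]phosphonate | CCOP(=O)(OCC)Cc1ccc(OCc2ccccc2)c(OCc2ccccc2)c1 | intermediate
3 | 2-hydroxy-3-methoxybenzaldehyde (o-vanillin) | COc1cccc(C=O)c1O | starting material
4 | 2-{(E)-2-[3,4-bis(benzyloxy)phenyl]ethenyl}-6-methoxyphenol | COc1cccc(/C=C/c2ccc(OCc3ccccc3)c(OCc3ccccc3)c2)c1O | intermediate
5 | 2-{(E)-2-[3,4-bis(benzyloxy)phenyl]ethenyl}-6-methoxycyclohexa-2,5-diene-1,4-dione | COC1=CC(=O)C=C(/C=C/c2ccc(OCc3ccccc3)c(OCc3ccccc3)c2)C1=O | intermediate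
6 | 3,5-bis(benzyloxy)benzaldehyde | O=Cc1cc(OCc2ccccc2)cc(OCc2ccccc2)c1 | starting material
7 | 1,2-bis(benzyloxy)-4-{(E)-2-[3,5-bis(benzyloxy)phenyl]ethenyl}benzene (tetra-O-benzylpiceatannol) | c1ccc(COc2cc(OCc3ccccc3)cc(/C=C/c3ccc(OCc4ccccc4)c(OCc4ccccc4)c3)c2)cc1 | intermediate
8 | zwitterion after the first C–C bond: quinone C5 alkylated by the stilbene, enolate oxygen on titanium (drawn metal-free), p-benzyloxybenzyl cation; the two new centres configured as C5 and C6 of 10 | COC1=CC(=O)[C@@H]([C@@H](c2cc(OCc3ccccc3)cc(OCc3ccccc3)c2)[CH+]c2ccc(OCc3ccccc3)c(OCc3ccccc3)c2)C(/C=C/c2ccc(OCc3ccccc3)c(OCc3ccccc3)c2)=C1[O-] | intermediate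
9 | bicyclic O-methyloxocarbenium enolate (drawn metal-free), configured as 10 | C[O+]=C1C([O-])=C(/C=C/c2ccc(OCc3ccccc3)c(OCc3ccccc3)c2)[C@H]2C(=O)[C@@H]1[C@@H](c1ccc(OCc3ccccc3)c(OCc3ccccc3)c1)[C@@H]2c1cc(OCc3ccccc3)cc(OCc3ccccc3)c1 | intermediate
10 | (1S,5S,6S,7S)-7-[3,4-bis(benzyloxy)phenyl]-6-[3,5-bis(benzyloxy)phenyl]-4-{(E)-2-[3,4-bis(benzyloxy)phenyl]ethenyl}-3-hydroxybicyclo[3.2.1]oct-3-ene-2,8-dione (C7 aryl endo, syn to the C2–C4 bridge; C6 aryl exo) | O=C1C(O)=C(/C=C/c2ccc(OCc3ccccc3)c(OCc3ccccc3)c2)[C@H]2C(=O)[C@@H]1[C@@H](c1ccc(OCc3ccccc3)c(OCc3ccccc3)c1)[C@@H]2c1cc(OCc3ccccc3)cc(OCc3ccccc3)c1 | intermediate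
11 | (1S,5S,6S,7S)-7-[3,4-bis(benzyloxy)phenyl]-6-[3,5-bis(benzyloxy)phenyl]-4-{(E)-2-[3,4-bis(benzyloxy)phenyl]ethenyl}-2,8-dioxobicyclo[3.2.1]oct-3-en-3-yl trifluoromethanesulfonate | O=C1C(OS(=O)(=O)C(F)(F)F)=C(/C=C/c2ccc(OCc3ccccc3)c(OCc3ccccc3)c2)[C@H]2C(=O)[C@@H]1[C@@H](c1ccc(OCc3ccccc3)c(OCc3ccccc3)c1)[C@@H]2c1cc(OCc3ccccc3)cc(OCc3ccccc3)c1 | intermediate
12 | (1R,5S,6S,7S)-7-[3,4-bis(benzyloxy)phenyl]-6-[3,5-bis(benzyloxy)phenyl]-4-{(E)-2-[3,4-bis(benzyloxy)phenyl]ethenyl}bicyclo[3.2.1]oct-3-ene-2,8-dione | O=C1C=C(/C=C/c2ccc(OCc3ccccc3)c(OCc3ccccc3)c2)[C@H]2C(=O)[C@@H]1[C@@H](c1ccc(OCc3ccccc3)c(OCc3ccccc3)c1)[C@@H]2c1cc(OCc3ccccc3)cc(OCc3ccccc3)c1 | intermediate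
13 | (1R,5S,6S,7S)-7-(3,4-dihydroxyphenyl)-6-(3,5-dihydroxyphenyl)-4-[(E)-2-(3,4-dihydroxyphenyl)ethenyl]bicyclo[3.2.1]oct-3-ene-2,8-dione | O=C1C=C(/C=C/c2ccc(O)c(O)c2)[C@H]2C(=O)[C@@H]1[C@@H](c1ccc(O)c(O)c1)[C@@H]2c1cc(O)cc(O)c1 | target

Total step count: 8. Longest linear sequence: 7 steps (steps 1, 2, 3, 5, 6, 7, 8).

Steps most likely to fail

Step 5. The hindered and only moderately nucleophilic stilbene may add too slowly to the chelated quinone, and the electron-rich styryl arm of 5 may compete for the Lewis acid or act as the alkene partner. Cation 8 may collapse on the C4 carbonyl oxygen and aromatise, the adduct may rearrange under acid before the quench, and facial selectivity may be poor. The fallback keeps the styryl arm out of the cycloaddition and attaches it afterwards by cross-coupling. Commercial 2-bromo-6-methoxyphenol is oxidised with (KSO3)2NO to 2-bromo-6-methoxy-1,4-benzoquinone F1, a smaller and more electrophilic partner without a competing alkene. The same titanium TADDOLate cycloaddition with stilbene 7 should give the 4-bromo-3-hydroxy bicycle F2, configured as 10. Suzuki–Miyaura coupling of this β-bromoenone (Pd(dppf)Cl2, K3PO4, THF–H2O, 50 °C) with the (E)-styrylboronic ester F3, made from commercial 3,4-bis(benzyloxy)benzaldehyde and CH2(Bpin)2/LiTMP by boron-Wittig olefination, then gives 10. This fallback sets out from 7 and comes back at 10.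

Step 8. The Lewis acid may assist heterolysis of the C1–C7 bond (a p-oxybenzyl carbon on a 1,3-dicarbonyl carbon) with rearomatisation of the six-membered ring. Escaping benzyl cations may C-benzylate the electron-rich rings, and cleavage of six ethers may stay incomplete. The fallback replaces the benzyl ethers by allyl ethers, so that the last operation runs under neutral palladium catalysis. Phosphonate 2 is hydrogenolysed (H2, Pd/C, EtOH) to diethyl (3,4-dihydroxybenzyl)phosphonate F4 and alkylated (allyl bromide, K2CO3, acetone) to diethyl [3,4-bis(allyloxy)benzyl]phosphonate F5. Olefination of 3 (NaH, THF) gives the allyl-protected phenol F6, and (KSO3)2NO oxidation gives the allyl-protected quinone F7. Commercial piceatannol and allyl bromide (K2CO3, DMF) give tetra-O-allylpiceatannol F8. The conditions of step 5 applied to F7 and F8 should give the hexa-O-allyl diosphenol F9, and Tf2O/2,6-lutidine its enol triflate F10. Pd(PPh3)4 with HCO2H/Et3N in THF at 40 °C should then reduce the triflate and remove all six allyl groups as propene in one flask. This fallback sets out from 2 and comes back at 13.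

Step 2. Deprotonation of the phenol gives a phenoxide that deactivates the ortho aldehyde, so that olefination may stall while the phosphonate anion decays. The fallback masks the phenol during the olefination. Compound 3 is protected (MOMCl, iPr2NEt, CH2Cl2) as 3-methoxy-2-(methoxymethoxy)benzaldehyde F11 and olefinated with 2 (KOtBu, THF) to the protected stilbene F12. Acetal cleavage (HCl, MeOH, 40 °C) returns 4. This fallback sets out from 3 and comes back at 4.

Further compounds
F1 | step 5 | 2-bromo-6-methoxycyclohexa-2,5-diene-1,4-dione | COC1=CC(=O)C=C(Br)C1=O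
F2 | step 5 | 7-[3,4-bis(benzyloxy)phenyl]-6-[3,5-bis(benzyloxy)phenyl]-4-bromo-3-hydroxybicyclo[3.2.1]oct-3-ene-2,8-dione, configured as 10 | O=C1C(O)=C(Br)[C@H]2C(=O)[C@@H]1[C@@H](c1ccc(OCc3ccccc3)c(OCc3ccccc3)c1)[C@@H]2c1cc(OCc3ccccc3)cc(OCc3ccccc3)c1
F3 | step 5 | 2-{(E)-2-[3,4-bis(benzyloxy)phenyl]ethenyl}-4,4,5,5-tetramethyl-1,3,2-dioxaborolane | CC1(C)OB(/C=C/c2ccc(OCc3ccccc3)c(OCc3ccccc3)c2)OC1(C)C
F4 | step 8 | diethyl (3,4-dihydroxybenzyl)phosphonate | CCOP(=O)(OCC)Cc1ccc(O)c(O)c1
F5 | step 8 | diethyl [3,4-bis(allyloxy)benzyl]phosphonate | CCOP(=O)(OCC)Cc1ccc(OCC=C)c(OCC=C)c1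
F6 | step 8 | 2-{(E)-2-[3,4-bis(allyloxy)phenyl]ethenyl}-6-methoxyphenol | COc1cccc(/C=C/c2ccc(OCC=C)c(OCC=C)c2)c1O
F7 | step 8 | 2-{(E)-2-[3,4-bis(allyloxy)phenyl]ethenyl}-6-methoxycyclohexa-2,5-diene-1,4-dione | COC1=CC(=O)C=C(/C=C/c2ccc(OCC=C)c(OCC=C)c2)C1=O
F8 | step 8 | 1,2-bis(allyloxy)-4-{(E)-2-[3,5-bis(allyloxy)phenyl]ethenyl}benzene (tetra-O-allylpiceatannol) | C=CCOc1cc(OCC=C)cc(/C=C/c2ccc(OCC=C)c(OCC=C)c2)c1
F9 | step 8 | hexa-O-allyl analogue of 10, same configuration | O=C1C(O)=C(/C=C/c2ccc(OCC=C)c(OCC=C)c2)[C@H]2C(=O)[C@@H]1[C@@H](c1ccc(OCC=C)c(OCC=C)c1)[C@@H]2c1cc(OCC=C)cc(OCC=C)c1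
F10 | step 8 | hexa-O-allyl analogue of 11, same configuration | O=C1C(OS(=O)(=O)C(F)(F)F)=C(/C=C/c2ccc(OCC=C)c(OCC=C)c2)[C@H]2C(=O)[C@@H]1[C@@H](c1ccc(OCC=C)c(OCC=C)c1)[C@@H]2c1cc(OCC=C)cc(OCC=C)c1
F11 | step 2 | 3-methoxy-2-(methoxymethoxy)benzaldehyde | COCOc1c(OC)cccc1C=O
F12 | step 2 | 1,2-bis(benzyloxy)-4-{(E)-2-[3-methoxy-2-(methoxymethoxy)phenyl]ethenyl}benzene | COCOc1c(OC)cccc1/C=C/c1ccc(OCc2ccccc2)c(OCc2ccccc2)c1
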